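3 questions about 2 flasks stand here, with the scheme and the settings.

    E → L (k1 = 0.13 s⁻¹, Ea1 = 87.0 kJ mol⁻¹)
    E + E ⇌ E2 (K2 = 2100 L mol⁻¹, k2 = 1100 L mol⁻¹ s⁻¹, Ea2 = 41.0 kJ mol⁻¹, ΔH2 = −9.00 kJ mol⁻¹)
    E + L → E.L (k3 = 470 L mol⁻¹ s⁻¹, Ea3 = 48.0 kJ mol⁻¹)
    D ⇌ E, rate k4*(cs4 - [E]) while solid is left; crystals form when [E] > cs4 (cs4 = 0.042 mM, k4 = 1.1 s⁻¹)
    L → J (k5 = 0.084 s⁻¹, Ea5 = 88.0 kJ mol⁻¹)
    (constants at 40 °C)

in all of them: D 0.20 mM; time 20 s
- grey: temperature 40 °C
- teal: temperature 55 °C

- in percentages every species weighs as the D in it: one E2 or E.L counts as two
- a step written with two of one species runs at k times the square of its concentration and takes two of it each time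
- as a solid, counted per litre of solution: D
- the constants hold at 40 °C; other temperatures follow from the activation energies and enthalpies
- at the start none of D is in solution
- what has only dissolved of D counts as not reacted

1. which flask leads in amount of L, in percent of the D charged ("all alike" within 1.5 percentage points) (grey / teal / all alike)
2. how much L is there at the end, in percent of the D charged: grey
3. how much L is there at the end, in percent of the D charged: teal

Dissolution beats ring closure in both flasks, 1.1 s⁻¹ against 0.13 s⁻¹ in grey and 0.599 s⁻¹ in teal. So I take it as fast and hold c_E in a quasi-steady state while solid remains: solubility times the dissolution coefficient, over the sum of that coefficient and the closure constant. That gives 0.0376 mM in grey and 0.0272 mM in teal. In grey the dimer constant times c_E is 0.0789, so I neglect the open dimer.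

Grey gives 0.488 for my drain number N, the closure rate at that level times the time, over the charge of D. It is the share of the charge that closure could carry off through the solution in the time. Well below one, my reckoning has solid outlasting the time with L still being fed; well above one, it has the solid ending before the time. Grey stays below, but teal gives 1.63, and its solid should end at 10.6 s.

N picks the side but not the amount of L, so one number is not enough; the pseudo-first-order loss of L, to J and to capture by E, has to be added. In grey, L climbs under a loss constant of 0.102 s⁻¹ and reaches 20.9%. In teal, the constant to J is 0.394 s⁻¹ and the loss constant is 0.423 s⁻¹, so I put L near 19.2% when the solid ends. Then 9.39 s of decay at the constant to J, with the remaining E still closing, leave 1.32%. I expect grey to lead, with more L than teal.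

The forecast says grey, with 20% (18% to 22%) in grey and 1% (0.6% to 1.6%) in teal, since when hot “the faster drain uses up the solid”. The simulation gives grey ahead, with 20.3% in grey and 1.41% in teal.

A flask like teal kept at 30 °C has a closure constant of 0.0432 s⁻¹, so c_E is 0.0404 mM and N is 0.174, below grey's 0.488. The same rise under its loss constant of 0.0379 s⁻¹ gives 12.2% of L. That flask ends with 11.8% of L and 58.3% of D still solid.

Its constants were set for the occasion; the rest is arithmetic.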